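## Retrosynthetic overview

- **Feature:** in ring A, C4a carries the C4 carbonyl and both of its neighbours bear oxygen: C8a (O1 of pyranone ring C) and C5 (the chelated OH). Both sites are ortho to the carbonyl and meta to the C7 OMe, so one symmetric 2,6-difluoro-4-methoxyphenyl ketone can stand in for both C–O bonds.
- **Last disconnection:** C5–OH ⇒ C5–OBn ⇒ C5–F, by SNAr with benzyl oxide on the 5-fluoroflavone followed by hydrogenolysis.
- **Key disconnection:** O1–C8a, by attack of the 1,3-diketone enolate oxygen on one of two equivalent ortho fluorides. This closes ring C, the only ring that is built; rings A and B are purchased.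
- **Early disconnections:** C2–C3 by crossed Claisen condensation of 2,6-difluoro-4-methoxyacetophenone with methyl 3,4,5-trimethoxybenzoate. C4–C4a by lithiation of 3,5-difluoroanisole between the fluorines and Weinreb acetylation.

Key step: step 3

Remark on the chemistry: the target is a planar flavone with no stereogenic centre, axis or plane. It therefore has no enantiomers and the route needs no stereocontrol. Intermediates 4 and 11 carry only a transient sp3 centre and are racemic.

## Route

Step 1
Reactants: 1 3,5-difluoroanisole; 2 N-methoxy-N-methylacetamide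
Product: 5 1-(2,6-difluoro-4-methoxyphenyl)ethanone, via aryllithium 3 (not isolated), via tetrahedral lithium adduct 4 (not isolated)
Conditions: n-BuLi (1.05 equiv), THF, −78 °C, 1 h; then 2, −78 → 0 °C; 1 M HCl
Reagents that add atoms: none
Why: Directed ortho-lithiation removes the ring proton flanked by both fluorines (the most acidic C–H of 1), aryllithium 3 is kept at −78 °C so that LiF loss to an aryne stays slow, and it adds only once to the Weinreb amide because the N-methoxy-chelated adduct 4 holds until the acid quench (Weinreb ketone synthesis).

Step 2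
Reactants: 5 1-(2,6-difluoro-4-methoxyphenyl)ethanone; 6 methyl 3,4,5-trimethoxybenzoate
Product: 9 1-(2,6-difluoro-4-methoxyphenyl)-3-(3,4,5-trimethoxyphenyl)propane-1,3-dione, via lithium enolate 7 (not isolated), via lithium diketonate 8 (not isolated)
Conditions: LiHMDS (2.2 equiv), THF, −78 °C; then 6, −78 °C → rt; 1 M HCl
Reagents that add atoms: none
Why: Crossed Claisen condensation: ketone 5 is converted completely into enolate 7 before the non-enolisable ester 6 is added, so self-condensation has no partner, and the second equivalent of base stores the product as chelated diketonate 8, which drives the equilibrium and, being anionic, shields the ring fluorides from the lithium methoxide that is released.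

Step 3
Reactants: 9 1-(2,6-difluoro-4-methoxyphenyl)-3-(3,4,5-trimethoxyphenyl)propane-1,3-dione
Product: 12 5-fluoro-7-methoxy-2-(3,4,5-trimethoxyphenyl)-4H-chromen-4-one, via potassium enolate 10 (not isolated), via Meisenheimer adduct 11 (not isolated)
Conditions: K2CO3 (2 equiv), dry DMF (0.05 M), 70 °C
Reagents that add atoms: none
Why: Carbonate removes a C3 proton of 9 to give enolate 10; in DMF the loosely bound potassium lets the C3–C4 bond rotate out of the U-shaped chelate, the oxygen on the trimethoxybenzoyl carbon then sits over a fluorine-bearing ortho carbon and adds to it to give σ-adduct 11, whose charge runs through C4a into the C4 carbonyl, and loss of fluoride restores the arene and forms O1–C8a. The closest known reaction type is the base-mediated, metal-free intramolecular SNAr O-arylation of 1-(2-haloaryl)-1,3-diketones to chromones and flavones, for which fluoride is the best leaving group. Ring C closes as a six-membered ring by addition–elimination at an sp2 carbon, formally 6-endo-trig with respect to the C8a=C4a bond that takes up the charge. No stereocentre is created, since C8a is sp3 only in transient 11. The step needs O- over C-arylation and reaction of one fluoride only: attack by C3 or by the C4 oxygen would have to close a four-membered ring, the two fluorides are interchanged by rotation about the aryl–C4 bond and so lead to the same product, and the C7 methoxy is meta to both and feeds no electron density to the reacting carbon. After closure the C5 fluoride has no internal nucleophile left, and dilution together with the moderate temperature should hold back its intermolecular displacement.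

Step 4
Reactants: 12 5-fluoro-7-methoxy-2-(3,4,5-trimethoxyphenyl)-4H-chromen-4-one
Product: 13 5-(benzyloxy)-7-methoxy-2-(3,4,5-trimethoxyphenyl)-4H-chromen-4-one
Conditions: BnOH (1.2 equiv), NaH (1.2 equiv), THF–DMF, 0 °C → rt
Reagents that add atoms: benzyl alcohol, OCc1ccccc1
Why: Intermolecular SNAr (addition–elimination) by benzyl oxide at C5, whose fluoride is ortho to the carbonyl-bearing C4a and meta to both the C7 methoxy and O1, so the charge of the adduct is taken up by the C4 carbonyl without opposition from a donor, and fluoride leaves far more readily than the para-placed C7 methoxide.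

Step 5
Reactants: 13 5-(benzyloxy)-7-methoxy-2-(3,4,5-trimethoxyphenyl)-4H-chromen-4-one
Product: 14 corymbosin, 5-hydroxy-7-methoxy-2-(3,4,5-trimethoxyphenyl)-4H-chromen-4-one
Conditions: H2 (1 atm), 10% Pd/C, EtOAc–MeOH, rt, stopped after one equivalent of H2
Reagents that add atoms: none
Why: Catalytic hydrogenolysis of the benzylic C–O bond should be much faster at 1 atm than saturation of the conjugated C2=C3 bond of a flavone, the four aryl methyl ethers are inert, and the freed 5-OH is held in a hydrogen bond to the C4 carbonyl.

## Compound list

| No. | Name | SMILES | Role |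
|---|---|---|---|
| 1 | 3,5-difluoroanisole | COc1cc(F)cc(F)c1 | starting material |
| 2 | N-methoxy-N-methylacetamide | CON(C)C(C)=O | starting material |
| 3 | (2,6-difluoro-4-methoxyphenyl)lithium | COc1cc(F)c([Li])c(F)c1 | intermediate |
| 4 | lithium 1-(2,6-difluoro-4-methoxyphenyl)-1-[methoxy(methyl)amino]ethan-1-olate (racemic) | COc1cc(F)c(C(C)(O[Li])N(C)OC)c(F)c1 | intermediate |
| 5 | 1-(2,6-difluoro-4-methoxyphenyl)ethanone | COc1cc(F)c(C(C)=O)c(F)c1 | intermediate |
| 6 | methyl 3,4,5-trimethoxybenzoate | COC(=O)c1cc(OC)c(OC)c(OC)c1 | starting material |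
| 7 | lithium 1-(2,6-difluoro-4-methoxyphenyl)ethen-1-olate | C=C(O[Li])c1c(F)cc(OC)cc1F | intermediate |
| 8 | lithium (Z)-diketonate of 9 | COc1cc(F)c(C(=O)/C=C(\O[Li])c2cc(OC)c(OC)c(OC)c2)c(F)c1 | intermediate |
| 9 | 1-(2,6-difluoro-4-methoxyphenyl)-3-(3,4,5-trimethoxyphenyl)propane-1,3-dione | COc1cc(F)c(C(=O)CC(=O)c2cc(OC)c(OC)c(OC)c2)c(F)c1 | intermediate |
| 10 | potassium (Z)-enolate of 9 | COc1cc(F)c(C(=O)/C=C(\[O-])c2cc(OC)c(OC)c(OC)c2)c(F)c1.[K+] | intermediate |
| 11 | potassium 5,8a-difluoro-7-methoxy-2-(3,4,5-trimethoxyphenyl)-8aH-chromen-4-olate (σ-adduct, racemic) | COC1=CC2(F)OC(c3cc(OC)c(OC)c(OC)c3)=CC([O-])=C2C(F)=C1.[K+] | intermediate |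
| 12 | 5-fluoro-7-methoxy-2-(3,4,5-trimethoxyphenyl)-4H-chromen-4-one | COc1cc(F)c2c(=O)cc(-c3cc(OC)c(OC)c(OC)c3)oc2c1 | intermediate |
| 13 | 5-(benzyloxy)-7-methoxy-2-(3,4,5-trimethoxyphenyl)-4H-chromen-4-one | COc1cc(OCc4ccccc4)c2c(=O)cc(-c3cc(OC)c(OC)c(OC)c3)oc2c1 | intermediate |
| 14 | corymbosin | COc1cc(O)c2c(=O)cc(-c3cc(OC)c(OC)c(OC)c3)oc2c1 | target |

Total step count: 5
Longest linear sequence: 5 steps (1 → 5 → 9 → 12 → 13 → 14)

## Steps most likely to fail

**Step 3.**
- **What may go wrong:** traces of hydroxide in the carbonate may cleave the diketone by retro-Claisen reaction. The still activated C5 fluoride of the product may also be displaced intermolecularly, by enolate 10 or by dimethylamine from DMF. Either process could consume material faster than the ring closes.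
- **Fallback:** ring C is closed at O1–C2 instead, by classical cyclodehydration, setting out from ketone 5.
- One fluoride is exchanged for OH with the hydroxide surrogate 2-(methylsulfonyl)ethanol (NaH, DMF, 0 °C → rt).
- The first-formed ether 1-{2-fluoro-4-methoxy-6-[2-(methylsulfonyl)ethoxy]phenyl}ethanone F1 loses methyl vinyl sulfone by E1cB in the flask. This gives 1-(2-fluoro-6-hydroxy-4-methoxyphenyl)ethanone F2, whose phenoxide protects the second fluoride from substitution.
- The dianion of F2 (LiHMDS, 3.3 equiv, THF, −78 °C) is C-acylated with 3,4,5-trimethoxybenzoyl chloride. The product is 1-(2-fluoro-6-hydroxy-4-methoxyphenyl)-3-(3,4,5-trimethoxyphenyl)propane-1,3-dione F3.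
- Catalytic H2SO4 in AcOH at 90 °C dehydrates F3 to fluoroflavone 12, where the route is rejoined.

**Step 4.**
- **What may go wrong:** the C4 carbonyl of a flavone is a vinylogous ester and only a moderate activator. Substitution at C5 may be slow enough for benzyl oxide to add at C2 and degrade the pyranone by ring opening.
- **Fallback:** the oxygen is installed before ring closure, while the activating group is still a true aryl ketone, setting out from ketone 5.
- BnOH (1.0 equiv) and NaH in THF (0 °C → rt) replace one fluoride to give 1-[2-(benzyloxy)-6-fluoro-4-methoxyphenyl]ethanone F4.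
- Claisen condensation with ester 6 under the conditions of step 2 gives 1-[2-(benzyloxy)-6-fluoro-4-methoxyphenyl]-3-(3,4,5-trimethoxyphenyl)propane-1,3-dione F5.
- K2CO3 in DMF closes ring C onto the one remaining fluoride, which is meta to both alkoxy groups. This delivers benzyl ether 13 directly, where the route is rejoined before the hydrogenolysis.

**Step 2.**
- **What may go wrong:** acylation of the lithium enolate by the only moderately electrophilic ester may be slow. That would leave time for methoxide attack on the ring fluorides or for premature partial cyclisation, which would blur the isolation of 9.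
- **Fallback:** aldol addition and oxidation replace the acylation, setting out from ketone 5.
- Enolate 7 (LiHMDS, THF, −78 °C) is trapped with 3,4,5-trimethoxybenzaldehyde. This gives racemic 1-(2,6-difluoro-4-methoxyphenyl)-3-hydroxy-3-(3,4,5-trimethoxyphenyl)propan-1-one F6.
- Oxidation of the β-hydroxy ketone with IBX (EtOAc, reflux) erases the stereocentre and gives diketone 9, where the route is rejoined.

## Further compounds

F1 | step 3 | 1-{2-fluoro-4-methoxy-6-[2-(methylsulfonyl)ethoxy]phenyl}ethanone | COc1cc(F)c(C(C)=O)c(OCCS(C)(=O)=O)c1
F2 | step 3 | 1-(2-fluoro-6-hydroxy-4-methoxyphenyl)ethanone | COc1cc(O)c(C(C)=O)c(F)c1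
F3 | step 3 | 1-(2-fluoro-6-hydroxy-4-methoxyphenyl)-3-(3,4,5-trimethoxyphenyl)propane-1,3-dione | COc1cc(O)c(C(=O)CC(=O)c2cc(OC)c(OC)c(OC)c2)c(F)c1
F4 | step 4 | 1-[2-(benzyloxy)-6-fluoro-4-methoxyphenyl]ethanone | COc1cc(F)c(C(C)=O)c(OCc2ccccc2)c1
F5 | step 4 | 1-[2-(benzyloxy)-6-fluoro-4-methoxyphenyl]-3-(3,4,5-trimethoxyphenyl)propane-1,3-dione | COc1cc(F)c(C(=O)CC(=O)c2cc(OC)c(OC)c(OC)c2)c(OCc3ccccc3)c1
F6 | step 2 | 1-(2,6-difluoro-4-methoxyphenyl)-3-hydroxy-3-(3,4,5-trimethoxyphenyl)propan-1-one (racemic) | COc1cc(F)c(C(=O)CC(O)c2cc(OC)c(OC)c(OC)c2)c(F)c1
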